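Every addition to G spends one L, and J, the tris adduct, has taken 3 of them, so we count turnovers.

| flask | G | L | temperature | remark | time |
|---|---|---|---|---|---|
| elm | 0.011 M | 0.0132 M | 25 °C | the very flask that is asked about, followed so far |  |
| larch | 0.011 M | 0.020 M | 10 °C | run made earlier |  |
| flask | 0.011 M | 0.0132 M | 25 °C |  | 50 min |

| run | time / min | J / % | G / % |
|---|---|---|---|
| elm | 10.0 | 5.0 | 46.2 |
| elm | 20.0 | 7.9 | 36.7 |
| elm | 30.0 | 9.7 | 36.5 |
| elm | 40.0 | 9.5 | 34.1 |
| larch | 12.0 | 4.3 | 47.1 |
| larch | 25.0 | 9.9 | 30.7 |
| larch | 40.0 | 13.8 | 23.2 |
| larch | 50.0 | 15.7 | 21.4 |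

(readings scatter by 0.5 percentage points)

- gamma: change nothing and wait 25 min more
- zeta: at 50 min take out 90 % of the J then present, then wait 25 min
- theta: at 50 min add L, 100 % of the amount charged, then wait 25 min
- eta: at 50 min raise the temperature by 15 K, then wait 25 min

- J, in percent of the G first charged, at 50 min
- what to do for the largest gain in J; "none" if nothing gains more than 2 percentage points (gamma / zeta / theta / eta / none)
- J present, with what was taken out counted in, in percent of the G first charged, after theta
- J present, with what was taken out counted in, in percent of the G first charged, after eta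

- what is taken out of J is counted as made
- the earlier runs were read with a standard deviation of 0.5 percentage points
- additions bring no volume worth counting

The flask repeats the elm run, and its charge gives a turnover budget, the equivalents of L per G charged, of 1.20. Divided by 3, that is our bound from above: J at most 40.0 %. The G reading tightens it. At 40.0 min the elm run reads G at 34.1 %, so each G that reacted has paid at least one L, leaving at most 0.541 equivalents. A J needs two more turnovers, which caps J near 27.0 %.

From below stand the last J readings of the elm run, 9.7 % and 9.5 %, read with a scatter of 0.5 percentage points. The larch run, colder but with 1.82 equivalents, still climbs to 15.7 %. By hand the bracket closes no further, and we commit to its lower edge, near 9.5 %, since those two elm readings differ by 0.2 points, less than the scatter. Of the options, theta is the one that adds L, and it lifts the first ceiling to 80.0 %.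

The forecast gives 9.8 %, inside the bracket, chooses theta, and puts J at 42 % after theta, under that ceiling, and at 10 % after eta. Its ground: “That points to L running out, not to equilibrium.”

In the flask at 50.0 min, L, the limiting reagent, stands at 0.18 % of its charge, and X, E, J and D, each counted by its turnovers, make 1.20 against the budget of 1.20. J is 10.2 %. Theta is best, gaining 15 points, yet reaches 25.6 %, less than the forecast's 42 %; eta gives 10.3 %.

    L + E → J (k = 11.0 L mol⁻¹ min⁻¹, Ea = 52.0 kJ mol⁻¹)
    L + X → E (k = 15.5 L mol⁻¹ min⁻¹, Ea = 45.0 kJ mol⁻¹)
    L + J → D (k = 8.83 L mol⁻¹ min⁻¹, Ea = 37.0 kJ mol⁻¹)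
    G + L → X (k = 10.2 L mol⁻¹ min⁻¹, Ea = 42.0 kJ mol⁻¹)
    (constants at 25 °C)

A neighbouring flask, like this one but with 0.0033 M of L, has a budget of 0.300. Its G at 50.0 min stands at 75.4 %, so the same reckoning caps J at 2.69 %, and its J is 0.450 %.

The numbers in the tables stem from a simulated flask for an exercise, and the scatter is random.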